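Ring A of the coumarin (C4a, C5, C6, C7, C8, C8a; oxygen on C5 and C7, prenyl on C6) is treated as an isomer of a 2-pyranone ring in which O6 occupies the place of C6, while the future C6 waits outside the ring as the first methylene of a 4-methylpent-3-enyl chain on C7. Methoxide opens this pyranone at C5 and the chain methylene closes on the ester so formed; one operation thus makes the C5-C6 bond and the benzene ring and sets the prenyl group between two phenols without arene C-prenylation. The precursor is a 3-aryl-7-(4-methylpent-3-enyl)pyrano[4,3-b]pyran-2,5-dione with allyl-protected aryl hydroxyls.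

Key step: step 6

Remark (assumption): the target has no stereocentre. The double-bond geometries given for the enamino ester, the acrylate intermediate and the aminomethylene compound of one fallback are those expected to predominate; they equilibrate through push-pull conjugation and none reaches the target.

Step 1
Reactants: 1 triacetic acid lactone (4-hydroxy-6-methyl-2H-pyran-2-one); 2 prenyl bromide (1-bromo-3-methylbut-2-ene)
Product: 4 4-hydroxy-6-(4-methylpent-3-en-1-yl)-2H-pyran-2-one, via dilithium dianion of the lactone 3 (not isolated)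
Conditions: lithium diisopropylamide (2.2 equiv), THF, -78 °C; then 2 (0.95 equiv), -78 to 0 °C; aq HCl
Reagents that add atoms: none
Why: Alkylation of a 1,3-dicarbonyl-type dianion at its last-formed, most basic carbanion: the 6-methyl carbanion of 3 should displace bromide from the primary allylic halide in an SN2 reaction while the 4-oxide and C3 stay unreactive.

Step 2
Reactants: 5 2,4-dihydroxyphenylacetic acid
Product: 6 methyl 2-(2,4-dihydroxyphenyl)acetate
Conditions: MeOH, H2SO4 (cat.), reflux
Reagents that add atoms: methanol, CO
Why: Fischer esterification driven by methanol as solvent; the methyl ester is chosen over an allyl ester because the enolate of an allyl arylacetate could undergo ester-enolate Claisen rearrangement under the basic conditions of step 4.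

Step 3
Reactants: 6 methyl 2-(2,4-dihydroxyphenyl)acetate
Product: 7 methyl 2-[2,4-bis(allyloxy)phenyl]acetate
Conditions: allyl bromide (2.5 equiv), K2CO3 (3 equiv), acetone, reflux
Reagents that add atoms: allyl bromide, C=CCBr
Why: Double Williamson etherification of the two phenoxides under mild carbonate conditions that leave the methyl ester untouched; allyl is chosen because its later removal with zerovalent palladium spares the prenyl alkene, the lactone and the free 5-OH.

Step 4
Reactants: 7 methyl 2-[2,4-bis(allyloxy)phenyl]acetate; 8 tert-butoxybis(dimethylamino)methane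
Product: 9 methyl (E)-2-[2,4-bis(allyloxy)phenyl]-3-(dimethylamino)acrylate
Conditions: 8 (1.5 equiv), toluene, 90 °C
Reagents that add atoms: none
Why: Aminomethylenation of the benzylic ester methylene by an aminal ester, which releases tert-butoxide as internal base and should condense with the arylacetate far below the temperature at which aryl allyl ethers undergo Claisen rearrangement, giving the push-pull enamino ester as its E isomer.

Step 5
Reactants: 4 4-hydroxy-6-(4-methylpent-3-en-1-yl)-2H-pyran-2-one; 9 methyl (E)-2-[2,4-bis(allyloxy)phenyl]-3-(dimethylamino)acrylate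
Product: 11 3-[2,4-bis(allyloxy)phenyl]-7-(4-methylpent-3-enyl)-2H,5H-pyrano[4,3-b]pyran-2,5-dione, via Z-acrylate adduct 10 (not isolated)
Conditions: AcOH, 90 °C
Reagents that add atoms: none
Why: Known annulation of 4-hydroxy-2-pyranones with 3-(dimethylamino)acrylates: C3 of 4 should add to the protonated enamine carbon with loss of dimethylamine (addition-elimination), the acrylate equilibrates to the Z form 10 through conjugation with the enol, and the 4-OH then lactonises onto the ester, acetic acid at 90 °C being too weak an acid to hydrate the trisubstituted alkene.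

Step 6
Reactants: 11 3-[2,4-bis(allyloxy)phenyl]-7-(4-methylpent-3-enyl)-2H,5H-pyrano[4,3-b]pyran-2,5-dione
Product: 13 3-[2,4-bis(allyloxy)phenyl]-5,7-dihydroxy-6-(3-methylbut-2-en-1-yl)-2H-chromen-2-one, via ring-opened keto ester 12 (not isolated)
Conditions: NaOMe (4 equiv), MeOH-THF, 0 to 60 °C; then 1 M HCl, 0 °C, to pH 3
Reagents that add atoms: none
Why: Methoxide should add to the C5 carbonyl and expel O6 as the C7 dienolate, giving keto ester 12, in which the C7 ketone is flanked by C8 and by the chain methylene that carries the prenyl unit; under equilibrating conditions this methylene is enolised towards C7 and acylated by the C5 ester with loss of methoxide, and the cyclohexenedione so formed tautomerises to the 5,7-dihydroxy aromatic ring, whose phenoxide removes the product from every equilibrium. The closest known reaction types are the alkoxide-induced conversion of 6-(2-oxoalkyl)-2-pyranones and pyrano[4,3-b]pyran-2,5-diones into phloroglucinol- and resorcinol-type aromatics and the Claisen cyclisation of 5-oxoalkanoates to 2-alkylcyclohexane-1,3-diones, in which a ketone methylene likewise acylates an ester. Ring A closes in the 6-(enolendo)-exo-trig mode, because C7 and the attacking carbon both belong to the new ring, and no stereocentre is created. The step needs C5 to open while the O1-C2 lactone stays closed or recloses on O1, since a lactone re-formed only after aromatisation could engage either flanking phenol and would put part of the prenyl group on C8. The substrate should secure this in three ways: the ortho-allyloxyaryl group on C3 shields C2, attack at C2 gives only a 4-pyronolate ester that has no carbon nucleophile within reach of an ester and whose remaining lactone is deactivated by the negative charge, so that it can merely return to 11, and C8, the more acidic carbon of 12, could reach C5 only through a four-membered ring. Acidification at the end relactonises any material that is still open at C2.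

Step 7
Reactants: 13 3-[2,4-bis(allyloxy)phenyl]-5,7-dihydroxy-6-(3-methylbut-2-en-1-yl)-2H-chromen-2-one
Product: 14 3-[2,4-bis(allyloxy)phenyl]-5-hydroxy-7-methoxy-6-(3-methylbut-2-en-1-yl)-2H-chromen-2-one
Conditions: MeI (1.05 equiv), K2CO3 (1.1 equiv), acetone, 0 °C to rt
Reagents that add atoms: iodomethane, CI
Why: Williamson methylation under mono-anion control: 7-OH, para to C4a and so in through-conjugation with the lactone carbonyl along C4a-C4-C3-C2 and carrying only one ortho substituent, should ionise and react first, whereas 5-OH is hemmed in by the C6 prenyl group on one side and by the ring fusion with its peri C4-H on the other.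

Step 8
Reactants: 14 3-[2,4-bis(allyloxy)phenyl]-5-hydroxy-7-methoxy-6-(3-methylbut-2-en-1-yl)-2H-chromen-2-one
Product: 15 3-(2,4-dihydroxyphenyl)-5-hydroxy-7-methoxy-6-(3-methylbut-2-en-1-yl)-2H-chromen-2-one (CNP0305155.0)
Conditions: Pd(PPh3)4 (5 mol %), morpholine (6 equiv), THF, rt
Reagents that add atoms: none
Why: Tsuji-Trost deallylation: zerovalent palladium ionises the two aryl allyl ethers to allylpalladium complexes that morpholine captures, while the prenyl group (a plain trisubstituted alkene with no allylic leaving group), the methyl ether and the lactone are inert under these neutral conditions, which also avoid acid-induced cyclisation of the prenyl group onto 5-OH.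

Compound list
1 | triacetic acid lactone (4-hydroxy-6-methyl-2H-pyran-2-one) | Cc1cc(O)cc(=O)o1 | starting material
2 | prenyl bromide (1-bromo-3-methylbut-2-ene) | CC(C)=CCBr | starting material
3 | dilithium dianion of 1 (lithium 6-(lithiomethyl)-2-oxo-2H-pyran-4-olate) | [Li+].[Li+].[CH2-]C1=CC([O-])=CC(=O)O1 | intermediate
4 | 4-hydroxy-6-(4-methylpent-3-en-1-yl)-2H-pyran-2-one | CC(C)=CCCc1cc(O)cc(=O)o1 | intermediate
5 | 2,4-dihydroxyphenylacetic acid | O=C(O)Cc1ccc(O)cc1O | starting material
6 | methyl 2-(2,4-dihydroxyphenyl)acetate | COC(=O)Cc1ccc(O)cc1O | intermediate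
7 | methyl 2-[2,4-bis(allyloxy)phenyl]acetate | COC(=O)Cc1ccc(OCC=C)cc1OCC=C | intermediate
8 | tert-butoxybis(dimethylamino)methane | CC(C)(C)OC(N(C)C)N(C)C | starting material
9 | methyl (E)-2-[2,4-bis(allyloxy)phenyl]-3-(dimethylamino)acrylate | COC(=O)/C(=C/N(C)C)c1ccc(OCC=C)cc1OCC=C | intermediate
10 | methyl (Z)-2-[2,4-bis(allyloxy)phenyl]-3-[4-hydroxy-6-(4-methylpent-3-enyl)-2-oxo-2H-pyran-3-yl]acrylate | COC(=O)/C(=C\c1c(O)cc(CCC=C(C)C)oc1=O)c1ccc(OCC=C)cc1OCC=C | intermediate
11 | 3-[2,4-bis(allyloxy)phenyl]-7-(4-methylpent-3-enyl)-2H,5H-pyrano[4,3-b]pyran-2,5-dione | O=c1oc2cc(CCC=C(C)C)oc(=O)c2cc1-c1ccc(OCC=C)cc1OCC=C | intermediate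
12 | methyl 3-[2,4-bis(allyloxy)phenyl]-6-(6-methyl-2-oxohept-5-en-1-yl)-2-oxo-2H-pyran-5-carboxylate | COC(=O)c1cc(-c2ccc(OCC=C)cc2OCC=C)c(=O)oc1CC(=O)CCC=C(C)C | intermediate
13 | 3-[2,4-bis(allyloxy)phenyl]-5,7-dihydroxy-6-(3-methylbut-2-en-1-yl)-2H-chromen-2-one | Oc1cc2oc(=O)c(-c3ccc(OCC=C)cc3OCC=C)cc2c(O)c1CC=C(C)C | intermediate
14 | 3-[2,4-bis(allyloxy)phenyl]-5-hydroxy-7-methoxy-6-(3-methylbut-2-en-1-yl)-2H-chromen-2-one | COc1cc2oc(=O)c(-c3ccc(OCC=C)cc3OCC=C)cc2c(O)c1CC=C(C)C | intermediate
15 | 3-(2,4-dihydroxyphenyl)-5-hydroxy-7-methoxy-6-(3-methylbut-2-en-1-yl)-2H-chromen-2-one (CNP0305155.0) | COc1cc2oc(=O)c(-c3ccc(O)cc3O)cc2c(O)c1CC=C(C)C | target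

Total step count: 8. Longest linear sequence: 7 steps (steps 2 to 8, from 5); step 1 is a one-step side branch that joins at step 5.

Steps most likely to fail

Step 6. Three processes may interfere:
- Methoxide may add faster at the C2 lactone and park the material as the 4-pyronolate ester, so that productive opening at C5 becomes slow.
- The weakly acidic chain methylene may enolise too little beside the much more acidic C8, so that the reaction stalls at the ring-opened stage.
- Aromatisation while the C2 lactone is open would allow closure on the wrong phenol and scramble the prenyl group between C6 and C8.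

The fallback gives up the ring isomerisation, sets out from 7 and rejoins the route at 14, so that it also replaces step 7. Ester 7 is saponified (LiOH, THF-H2O, rt; then dilute HCl) to 2-[2,4-bis(allyloxy)phenyl]acetic acid F1. A Perkin condensation of F1 with commercially available 2,6-dihydroxy-4-methoxybenzaldehyde (Ac2O, Et3N, 110 °C) should give 3-[2,4-bis(allyloxy)phenyl]-7-methoxy-2-oxo-2H-chromen-5-yl acetate F2. Because the two hydroxyls of this aldehyde are equivalent, the 5-oxygen/7-methoxy pattern is fixed without any selectivity question. Methanolysis (K2CO3, MeOH, rt) frees 3-[2,4-bis(allyloxy)phenyl]-5-hydroxy-7-methoxy-2H-chromen-2-one F3. Alkylation of its 5-OH with 3-chloro-3-methylbut-1-yne (K2CO3, KI, CuI cat., acetone, reflux) gives 3-[2,4-bis(allyloxy)phenyl]-7-methoxy-5-[(2-methylbut-3-yn-2-yl)oxy]-2H-chromen-2-one F4. Semihydrogenation (H2, Pd/CaCO3 poisoned with Pb(OAc)2, quinoline, EtOAc, stopped after one equivalent) gives 3-[2,4-bis(allyloxy)phenyl]-7-methoxy-5-[(2-methylbut-3-en-2-yl)oxy]-2H-chromen-2-one F5. An aromatic Claisen rearrangement of F5 (N,N-diethylaniline, about 130 °C) should then deliver 14. The tertiary allyl ether rearranges well below the temperature needed by the two primary allyl ethers, and C6 is the only free ortho position of O5, so the prenyl group can arrive nowhere else.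

Step 7. Discrimination between the two phenols may be insufficient, leading to methylation at O5 or to double methylation. The fallback replaces direct alkylation by a protect-and-release sequence that sets out from 13 and rejoins at 14. Acetylation of both phenols (Ac2O, pyridine, rt) gives 3-[2,4-bis(allyloxy)phenyl]-6-(3-methylbut-2-en-1-yl)-2-oxo-2H-chromene-5,7-diyl diacetate F6. Acyl transfer to thiolate (PhSH, imidazole, N-methylpyrrolidinone, 0 °C) should remove the less hindered 7-acetate, which also has the better phenoxide leaving group, and give 3-[2,4-bis(allyloxy)phenyl]-7-hydroxy-6-(3-methylbut-2-en-1-yl)-2-oxo-2H-chromen-5-yl acetate F7. The now unique phenol is methylated (MeI, K2CO3, acetone, rt) to 3-[2,4-bis(allyloxy)phenyl]-7-methoxy-6-(3-methylbut-2-en-1-yl)-2-oxo-2H-chromen-5-yl acetate F8, and methanolysis (K2CO3, MeOH, rt) returns 14.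

Step 5. Carbon-carbon bond formation between C3 of the pyranone and the hindered, electron-rich alpha-aryl enamino ester may be slow in acetic acid, and prolonged heating in acid could begin to hydrate or cyclise the trisubstituted alkene. The fallback reverses the polarity of the coupling and forms the bond under basic conditions at low temperature; it sets out from 4 and rejoins at 11. Pyranone 4 is condensed at C3 with N,N-dimethylformamide dimethyl acetal (dioxane, rt) to (Z)-3-[(dimethylamino)methylidene]-6-(4-methylpent-3-en-1-yl)-2H-pyran-2,4(3H)-dione F9. The lithium enolate of ester 7 (LiN(SiMe3)2, THF, -78 °C) is added to F9 in a conjugate addition. Work-up and brief warming in AcOH (80 °C) then eliminates dimethylamine and lactonises through 10 to 11.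

Further compounds
F1 | step 6 | 2-[2,4-bis(allyloxy)phenyl]acetic acid | O=C(O)Cc1ccc(OCC=C)cc1OCC=C
F2 | step 6 | 3-[2,4-bis(allyloxy)phenyl]-7-methoxy-2-oxo-2H-chromen-5-yl acetate | COc1cc(OC(C)=O)c2cc(-c3ccc(OCC=C)cc3OCC=C)c(=O)oc2c1
F3 | step 6 | 3-[2,4-bis(allyloxy)phenyl]-5-hydroxy-7-methoxy-2H-chromen-2-one | COc1cc(O)c2cc(-c3ccc(OCC=C)cc3OCC=C)c(=O)oc2c1
F4 | step 6 | 3-[2,4-bis(allyloxy)phenyl]-7-methoxy-5-[(2-methylbut-3-yn-2-yl)oxy]-2H-chromen-2-one | COc1cc(OC(C)(C)C#C)c2cc(-c3ccc(OCC=C)cc3OCC=C)c(=O)oc2c1
F5 | step 6 | 3-[2,4-bis(allyloxy)phenyl]-7-methoxy-5-[(2-methylbut-3-en-2-yl)oxy]-2H-chromen-2-one | COc1cc(OC(C)(C)C=C)c2cc(-c3ccc(OCC=C)cc3OCC=C)c(=O)oc2c1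
F6 | step 7 | 3-[2,4-bis(allyloxy)phenyl]-6-(3-methylbut-2-en-1-yl)-2-oxo-2H-chromene-5,7-diyl diacetate | CC(=O)Oc1cc2oc(=O)c(-c3ccc(OCC=C)cc3OCC=C)cc2c(OC(C)=O)c1CC=C(C)C
F7 | step 7 | 3-[2,4-bis(allyloxy)phenyl]-7-hydroxy-6-(3-methylbut-2-en-1-yl)-2-oxo-2H-chromen-5-yl acetate | Oc1cc2oc(=O)c(-c3ccc(OCC=C)cc3OCC=C)cc2c(OC(C)=O)c1CC=C(C)C
F8 | step 7 | 3-[2,4-bis(allyloxy)phenyl]-7-methoxy-6-(3-methylbut-2-en-1-yl)-2-oxo-2H-chromen-5-yl acetate | COc1cc2oc(=O)c(-c3ccc(OCC=C)cc3OCC=C)cc2c(OC(C)=O)c1CC=C(C)C
F9 | step 5 | (Z)-3-[(dimethylamino)methylidene]-6-(4-methylpent-3-en-1-yl)-2H-pyran-2,4(3H)-dione | CN(C)/C=C1/C(=O)C=C(CCC=C(C)C)OC1=O
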